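Late in the runs the rise of the product falls away, and two chemists disagree about what that means for the red flask.

| flask | L | E | time |
|---|---|---|---|
| green | 0.500 M | 1.50 M |  |
| ochre | 0.250 M | 1.25 M |  |
| violet | 0.750 M | 1.50 M |  |
| red | 1.00 M | 4.50 M | 34 min |

- green run (time / min: [Q] / M): 1.9: 0.0455; 5.9: 0.1248; 11: 0.1907; 18: 0.2554; 25: 0.2926; 34: 0.3114
- ochre run (time / min: [Q] / M): 1.9: 0.0180; 5.9: 0.0562; 11: 0.0875; 18: 0.1158; 25: 0.1437; 34: 0.1599
- violet run (time / min: [Q] / M): 1.9: 0.0647; 5.9: 0.1765; 11: 0.2822; 18: 0.3715; 25: 0.4205; 34: 0.4527

(scatter of a reading: 0.002 M)

- Overall: L + E -> Q.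
- Constant volume, constant temperature.
- "The second partner" is E.
- An order is taken over about fifteen percent of the charge, up and down.

* apparent order in [L] of the starting rate, round the charge of the green run (the rate where two percent of its L have turned into Q) (one fixed amount of Q, the same in the runs compared)
* apparent order in [E] of the starting rate, round the charge of the green run (the rate where two percent of its L have turned into Q)
* Q in the red run at 34 min, as a share of the L charged

Both chemists start from the first green reading. It gives a mean rate of 0.0239 M min⁻¹, which over the cL and cE midway to that reading gives a second-order constant k of about 0.0340 M⁻¹ min⁻¹. Between the last two green readings, cQ rises at 0.00209 M min⁻¹, around a mean cQ of 0.302 M. With cL and cE reckoned from that cQ, one of each per Q, k would give 0.00806 M min⁻¹, so the rise is slower than that.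

The second chemist works with the fraction left and names one quantity, s, which comes to 0.0198 min⁻¹: the late shortfall per unit of Q, the rate k predicts minus the rate read, divided by cQ.

The first chemist reads s as a reverse step, which makes k/s an equilibrium constant of 1.72 M⁻¹. The forecast follows that view: 84% (74% to 91%), with orders 0.95 in cL (0.8 to 1.08) and 1.1 in cE (0.7 to 1.6). Its starting point is that “The late slowdown is far too strong for E consumption”.

The second chemist reads s as a drain on Q that does not return L. He concedes the green run to the plateau view: the drain time 1/s of 50.6 min is longer than the 34 min that run lasted, so in the green run a drained curve and a levelling curve are hard to tell apart.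

In the red run L is the limiting reagent, and the second chemist counts one E per L, which puts cE at 3.50 M once the L charge has turned. With that cE his pseudo-first-order constant is 0.119 min⁻¹, and on this reckoning hardly any L remains at 34 min, a fraction of 1.76%. His rise-and-drain curve gives a share of 59.1%, which is lower than the forecast.

The red run gives 60.0% at 34 min, 24 percentage points below the forecast and 0.90 points above the second chemist's share. The orders are 1.0 in cL and 1.0 in cE.

L + E ⇌ Q + J (0.03516 M⁻¹ min⁻¹, 0.005526 M⁻¹ min⁻¹); Q + E → G (0.003822 M⁻¹ min⁻¹); Q → Lx (0.003978 min⁻¹) At the red charge, Q + E → G has a constant per Q of 0.0172 min⁻¹, larger than the 0.00398 min⁻¹ of Q → Lx. Between the last two violet readings, cQ rises at 0.00358 M min⁻¹ where k predicts 0.0113 M min⁻¹, so s in the violet run reads 0.0177 min⁻¹.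

The data stem from a simulated flask for substances that don't exist.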